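(The data are calculated for an exercise; the scatter is artificial.)

**On the bench.** Over its first hours each flask loses solid substrate to dissolving, which does not count as reaction. The last solid readings of Tuesday's and Thursday's runs put the dissolved plateau at 25.5%. Both runs read 83% at 2.00 h, which gives a dissolving time of 1.82 h.

| setting | Tuesday's | Thursday's | ochre | amber | blue |
|---|---|---|---|---|---|
| solid substrate | 12 mM | 12 mM | 12 mM | 12 mM | 12 mM |
| reagent | 10.8 mM | 10.8 mM | 10.8 mM | 10.8 mM | 10.8 mM |
| scavenger | 11 mM | 31 mM | 18.0 mM | 27.0 mM | 40.0 mM |
| free catalyst | 2.2 mM | 2.2 mM | 2.2 mM | 2.2 mM | 2.2 mM |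
| remark | run made earlier | run made earlier |  |  |  |
| time |  |  | 10 h | 10 h | 10 h |

| run | time / h | solid substrate / % | product / % |
|---|---|---|---|
| Tuesday's | 0.250 | 93 | 1 |
| Tuesday's | 0.833 | 89 | 1 |
| Tuesday's | 1.33 | 86 | 0 |
| Tuesday's | 2.00 | 83 | 3 |
| Tuesday's | 3.00 | 78 | 1 |
| Tuesday's | 4.00 | 75 | 8 |
| Tuesday's | 5.00 | 76 | 1 |
| Thursday's | 0.667 | 94 | 0 |
| Thursday's | 1.33 | 89 | 0 |
| Thursday's | 2.00 | 83 | 3 |
| Thursday's | 3.00 | 80 | 0 |
| Thursday's | 4.00 | 75 | 2 |
| Thursday's | 5.00 | 73 | 7 |

(each reading ± 2 percentage points)

- solid, in amounts per volume of the solution: solid substrate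
- at the start none of the solid substrate is in solution
- what has only dissolved of solid substrate counts as not reacted

1. part of the solid substrate that has reacted (what has only dissolved counts as not reacted) at the end, ochre
2. part of the solid substrate that has reacted (what has only dissolved counts as not reacted) at the end, amber
3. part of the solid substrate that has reacted (what has only dissolved counts as not reacted) at the end, blue
4. what raising the concentration of scavenger from its lowest to its highest value here does to the part of the solid substrate that has reacted (what has only dissolved counts as not reacted) (changes below 5 percentage points count as none) (no change / it falls / it rises)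

**My reckoning.** I take the reaction rate as proportional to the dissolved share. Integrated, the reacted share is the pace times the plateau hours, which are the elapsed time minus the dissolving time multiplied by the part of the plateau reached. The last four product readings, each scattered by 2 percentage points, average 4.50% near 4.50 h, which holds 2.83 h plateau hours. So the pace is 0.0159 h⁻¹, the share reacted per plateau hour. The 10 h run holds 8.19 h plateau hours, so I expect 13.0% reacted.

**Leave alone.** I keep scavenger as charged: the product readings at 4.00 h and 5.00 h average 4.50% in the 11 mM run and 4.50% in the 31 mM run, each reading scattered by 2 points.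

**The forecast.** It says 10%, 10% and 10%, with no change, “since the solid keeps the solution saturated”. My figure is higher.

**The result.** Ochre, amber and blue give 15.0%, 15.1% and 15.1%: no change, a change of 0.18 points.

    reagent + free catalyst → catalyst intermediate A (k = 4.50 M⁻¹ min⁻¹)
    catalyst intermediate A ⇌ released group + catalyst intermediate B (K = 0.00940 M, k = 0.0460 min⁻¹)
    starting material + catalyst intermediate B → catalyst intermediate C (k = 0.730 M⁻¹ min⁻¹)
    catalyst intermediate C ⇌ free catalyst + product (K = 0.0340 M, k = 0.0460 min⁻¹)
    reagent + released group ⇌ idle adduct, settled at all times (K = 42.0 M⁻¹)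
    scavenger + released group → scavenged by-product (k = 1.30 M⁻¹ min⁻¹)
    solid substrate ⇌ starting material, rate k7*(cs7 - [starting material]) while solid is left; crystals form when [starting material] > cs7 (solubility = 3.20 mM, k = 0.00730 min⁻¹)

**Not at rest.** The true dissolving time of 2.28 h gives ochre 7.75 h plateau hours, so its 15.0% comes to 0.0194 h⁻¹ on average, against my 0.0159 h⁻¹. Scaled to a quarter of the catalyst, my pace gives 3.25% for the neighbour with 0.55 mM of free catalyst, which stands at 4.19%. Left until 100 h, ochre reaches 89.6%, the reagent's charge over the solid's being 90.0%. That limiting reagent is down to 0%, while 10.4% stays as starting material and free catalyst is back at 75.1%.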